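**Retrosynthetic overview**
1. The 11-membered carbocycle is closed last by an intramolecular aldol condensation of seco-dialdehyde 24, which forms C6=C7 and the E-enal in one operation (instead of an NHK or RCM closure).
2. The threo epoxy ester comes from erythro epoxy alcohol 18 by Mitsunobu inversion with senecioic acid; 18 comes from a matched Sharpless epoxidation of divinyl carbinol 17; the side chain is finished by cross-metathesis.
3. 17 comes from enal 11 and alkyne 13 by asymmetric zinc alkynylation (C1–C11 bond), then trans-hydrostannation and methylation (E-C10=C11).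
4. 11 comes from a Johnson–Claisen chirality transfer (quaternary C4, E-C2=C3) on the D-glyceraldehyde-derived allylic alcohol 4, itself made by carboalumination of pent-1-en-4-yne.
5. Ring order: oxirane first (step 10), carbocycle last (step 15).

Assumption: ring atoms are numbered C1 (acyloxy carbon) to C11 (methyl-bearing oxirane carbon) in the direction of the SMILES, C20 is the formyl carbon, the target is (1S,4R,10R,11S) with 2E, 6E (enal) and an E side chain, and compounds 1, 2, 5, 12, 19 and 21 are taken as commercial.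

**Route**

Step 1
Reactants: 1 pent-1-en-4-yne; 2 (R)-2,2-dimethyl-1,3-dioxolane-4-carbaldehyde
Product: 4 (1S,2E)-1-[(4R)-2,2-dimethyl-1,3-dioxolan-4-yl]-3-methylhexa-2,5-dien-1-ol, via alkenylalane 3 (not isolated)
Conditions: Me3Al, Cp2ZrCl2 (20 mol %), CH2Cl2, 0 °C → rt; then 2, −78 → 0 °C; aq. KNaC4H4O6; chromatography
Reagents that add atoms: trimethylaluminium, C[Al](C)C
Why: Negishi zirconium-catalysed carboalumination adds Me and Al syn across the terminal alkyne only (E-alkenylalane, C4 methyl cis to the metal), and the alkenylalane adds to the α-alkoxy aldehyde under Felkin–Anh control to give mainly the anti (1S) carbinol, which is separated from the minor syn epimer.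

Step 2
Reactants: 4 (1S,2E)-1-[(4R)-2,2-dimethyl-1,3-dioxolan-4-yl]-3-methylhexa-2,5-dien-1-ol; 5 triethyl orthoacetate
Product: 7 ethyl (3R,4E)-5-[(4S)-2,2-dimethyl-1,3-dioxolan-4-yl]-3-methyl-3-(prop-2-en-1-yl)pent-4-enoate, via mixed ketene acetal 6 (not isolated)
Conditions: EtCO2H (cat.), neat 5, 140 °C, EtOH distilled off
Reagents that add atoms: none
Why: Johnson–Claisen rearrangement through a chair transition state with the dioxolanyl group equatorial transfers the (S) carbinol chirality suprafacially to the new quaternary carbon C4 (R), forms the E C2=C3 alkene and brings in C5–C6 as the ester.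

Step 3
Reactants: 7 ethyl (3R,4E)-5-[(4S)-2,2-dimethyl-1,3-dioxolan-4-yl]-3-methyl-3-(prop-2-en-1-yl)pent-4-enoate
Product: 8 (3R,4E)-5-[(4S)-2,2-dimethyl-1,3-dioxolan-4-yl]-3-methyl-3-(prop-2-en-1-yl)pent-4-en-1-ol
Conditions: LiAlH4, Et2O, 0 °C; then H2O, aq. NaOH
Reagents that add atoms: none
Why: Hydride reduction of the ester to the primary alcohol (C6) leaves the acetonide and the unactivated alkenes untouched.

Step 4
Reactants: 8 (3R,4E)-5-[(4S)-2,2-dimethyl-1,3-dioxolan-4-yl]-3-methyl-3-(prop-2-en-1-yl)pent-4-en-1-ol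
Product: 9 tert-butyl{[(3R,4E)-5-[(4S)-2,2-dimethyl-1,3-dioxolan-4-yl]-3-methyl-3-(prop-2-en-1-yl)pent-4-en-1-yl]oxy}diphenylsilane
Conditions: TBDPSCl, imidazole, DMF, rt
Reagents that add atoms: tert-butyl(chloro)diphenylsilane, CC(C)(C)[Si](Cl)(c1ccccc1)c1ccccc1
Why: Standard silylation masks the C6 hydroxyl with an acid-stable group that survives the periodic acid step and all later steps.

Step 5
Reactants: 9 tert-butyl{[(3R,4E)-5-[(4S)-2,2-dimethyl-1,3-dioxolan-4-yl]-3-methyl-3-(prop-2-en-1-yl)pent-4-en-1-yl]oxy}diphenylsilane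
Product: 11 (2E,4R)-4-{2-[(tert-butyldiphenylsilyl)oxy]ethyl}-4-methylhepta-2,6-dienal, via diol 10 (not isolated)
Conditions: H5IO6, EtOAc, rt
Reagents that add atoms: none
Why: One-pot acetonide hydrolysis and Malaprade glycol cleavage removes the sacrificial glyceraldehyde stereocentre and unveils C1 as an E-enal whose γ-carbon is quaternary, so it can neither epimerise nor deconjugate.

Step 6
Reactants: 12 hex-5-yn-1-ol
Product: 13 tert-butyl(hex-5-yn-1-yloxy)dimethylsilane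
Conditions: TBSCl, imidazole, CH2Cl2, rt
Reagents that add atoms: tert-butyl(chloro)dimethylsilane, CC(C)(C)[Si](C)(C)Cl
Why: Standard silylation masks the future C20 hydroxyl of the C20/C7–C11 fragment.

Step 7
Reactants: 11 (2E,4R)-4-{2-[(tert-butyldiphenylsilyl)oxy]ethyl}-4-methylhepta-2,6-dienal; 13 tert-butyl(hex-5-yn-1-yloxy)dimethylsilane
Product: 15 (7R,8E,10R)-1-[(tert-butyldimethylsilyl)oxy]-10-{2-[(tert-butyldiphenylsilyl)oxy]ethyl}-10-methyltrideca-8,12-dien-5-yn-7-ol, via alkynylzinc 14 (not isolated)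
Conditions: (S,S)-ProPhenol (20 mol %), Me2Zn, Ph3P=O (40 mol %), PhMe, 4 °C; then aq. NH4Cl
Reagents that add atoms: none
Why: Dinuclear zinc ProPhenol alkynylation of the enal is reagent-controlled (the nearest stereocentre is the remote quaternary C4) and the ligand antipode is chosen for Si-face delivery, assigned here by analogy with the known ProPhenol alkynylation facial sense and to be confirmed by Mosher ester analysis, giving the (R) carbinol at C1 by 1,2-addition.

Step 8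
Reactants: 15 (7R,8E,10R)-1-[(tert-butyldimethylsilyl)oxy]-10-{2-[(tert-butyldiphenylsilyl)oxy]ethyl}-10-methyltrideca-8,12-dien-5-yn-7-ol
Product: 16 (5Z,7R,8E,10R)-1-[(tert-butyldimethylsilyl)oxy]-10-{2-[(tert-butyldiphenylsilyl)oxy]ethyl}-10-methyl-6-(tributylstannyl)trideca-5,8,12-trien-7-ol
Conditions: Bu3SnH, [Cp*RuCl]4 (2.5 mol %), CH2Cl2, rt
Reagents that add atoms: tributyltin hydride, CCCC[SnH](CCCC)CCCC
Why: Hydroxyl-directed ruthenium-catalysed trans-hydrostannation adds H and Sn anti across the alkyne with tin on the carbon next to the carbinol, fixing the C10=C11 geometry (C9 trans to C1) while the alkenes are inert.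

Step 9
Reactants: 16 (5Z,7R,8E,10R)-1-[(tert-butyldimethylsilyl)oxy]-10-{2-[(tert-butyldiphenylsilyl)oxy]ethyl}-10-methyl-6-(tributylstannyl)trideca-5,8,12-trien-7-ol
Product: 17 (5E,7R,8E,10R)-1-[(tert-butyldimethylsilyl)oxy]-10-{2-[(tert-butyldiphenylsilyl)oxy]ethyl}-6,10-dimethyltrideca-5,8,12-trien-7-ol
Conditions: MeI, Pd(PPh3)4 (10 mol %), Cu(O2C-2-C4H3S), [NBu4][Ph2PO2], DMF, rt
Reagents that add atoms: iodomethane, CI
Why: Copper-assisted Stille methylation replaces tin by methyl with retention of alkene geometry and tolerates the free hydroxyl, giving the E-trisubstituted 2-methyl allylic alcohol.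

Step 10
Reactants: 17 (5E,7R,8E,10R)-1-[(tert-butyldimethylsilyl)oxy]-10-{2-[(tert-butyldiphenylsilyl)oxy]ethyl}-6,10-dimethyltrideca-5,8,12-trien-7-ol
Product: 18 (1R,2E,4R)-1-[(2R,3R)-3-{4-[(tert-butyldimethylsilyl)oxy]butyl}-2-methyloxiran-2-yl]-4-{2-[(tert-butyldiphenylsilyl)oxy]ethyl}-4-methylhepta-2,6-dien-1-ol
Conditions: t-BuOOH, Ti(OiPr)4 (20 mol %), D-(−)-DIPT (25 mol %), 4 Å MS, CH2Cl2, −20 °C
Reagents that add atoms: tert-butyl hydroperoxide, CC(C)(C)OO
Why: Sharpless asymmetric epoxidation in its matched kinetic-resolution mode delivers oxygen with D-(−)-tartrate to the face that gives the (10R,11S) oxirane of the target, erythro to the (1R) carbinol, while the C2=C3 alkene is the mismatched and neopentyl one and stays, and any minor C1 epimer from step 7 is left behind.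

Step 11
Reactants: 18 (1R,2E,4R)-1-[(2R,3R)-3-{4-[(tert-butyldimethylsilyl)oxy]butyl}-2-methyloxiran-2-yl]-4-{2-[(tert-butyldiphenylsilyl)oxy]ethyl}-4-methylhepta-2,6-dien-1-ol; 19 3-methylbut-2-enoic acid (senecioic acid)
Product: 20 (1S,2E,4R)-1-[(2S,3R)-3-{4-[(tert-butyldimethylsilyl)oxy]butyl}-2-methyloxiran-2-yl]-4-{2-[(tert-butyldiphenylsilyl)oxy]ethyl}-4-methylhepta-2,6-dien-1-yl 3-methylbut-2-enoate
Conditions: PPh3, DIAD, PhMe, 0 °C → rt
Reagents that add atoms: none
Why: Mitsunobu esterification displaces the activated allylic C1 oxygen by SN2 with inversion, turning the erythro alcohol into the threo (1S) senecioate of the target in one step, with SN2′ attack blocked by the quaternary C4 and no β-hydrogen available for elimination.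

Step 12
Reactants: 20 (1S,2E,4R)-1-[(2S,3R)-3-{4-[(tert-butyldimethylsilyl)oxy]butyl}-2-methyloxiran-2-yl]-4-{2-[(tert-butyldiphenylsilyl)oxy]ethyl}-4-methylhepta-2,6-dien-1-yl 3-methylbut-2-enoate; 21 2-methylbut-3-en-2-ol
Product: 22 (1S,2E,4R,6E)-1-[(2S,3R)-3-{4-[(tert-butyldimethylsilyl)oxy]butyl}-2-methyloxiran-2-yl]-4-{2-[(tert-butyldiphenylsilyl)oxy]ethyl}-8-hydroxy-4,8-dimethylnona-2,6-dien-1-yl 3-methylbut-2-enoate
Conditions: 21 (10 equiv), second-generation Hoveyda–Grubbs catalyst RuCl2(H2IMes)(=CH-C6H4-2-OiPr) (5 mol %), CH2Cl2, 40 °C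
Reagents that add atoms: none
Why: Olefin cross-metathesis engages only the terminal allyl group (the neopentyl C2=C3 alkene and the trisubstituted enoate are inert) and gives the E allylic tertiary alcohol side chain.

Step 13
Reactants: 22 (1S,2E,4R,6E)-1-[(2S,3R)-3-{4-[(tert-butyldimethylsilyl)oxy]butyl}-2-methyloxiran-2-yl]-4-{2-[(tert-butyldiphenylsilyl)oxy]ethyl}-8-hydroxy-4,8-dimethylnona-2,6-dien-1-yl 3-methylbut-2-enoate
Product: 23 (1S,2E,4R,6E)-8-hydroxy-1-[(2S,3R)-3-(4-hydroxybutyl)-2-methyloxiran-2-yl]-4-(2-hydroxyethyl)-4,8-dimethylnona-2,6-dien-1-yl 3-methylbut-2-enoate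
Conditions: Bu4NF, AcOH, THF, 0 °C → rt
Reagents that add atoms: none
Why: Acetic-acid-buffered fluoride removes both silyl ethers without touching the ester or the oxirane, and the triol is oxidised at once so that the C20 hydroxyl cannot open the oxirane.

Step 14
Reactants: 23 (1S,2E,4R,6E)-8-hydroxy-1-[(2S,3R)-3-(4-hydroxybutyl)-2-methyloxiran-2-yl]-4-(2-hydroxyethyl)-4,8-dimethylnona-2,6-dien-1-yl 3-methylbut-2-enoate
Product: 24 (1S,2E,4R,6E)-8-hydroxy-4,8-dimethyl-1-[(2S,3R)-2-methyl-3-(4-oxobutyl)oxiran-2-yl]-4-(2-oxoethyl)nona-2,6-dien-1-yl 3-methylbut-2-enoate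
Conditions: Dess–Martin periodinane, NaHCO3, CH2Cl2, 0 °C → rt
Reagents that add atoms: none
Why: Buffered Dess–Martin oxidation converts both primary alcohols into aldehydes (C6 and C20) while the tertiary allylic alcohol cannot be oxidised.

Step 15
Reactants: 24 (1S,2E,4R,6E)-8-hydroxy-4,8-dimethyl-1-[(2S,3R)-2-methyl-3-(4-oxobutyl)oxiran-2-yl]-4-(2-oxoethyl)nona-2,6-dien-1-yl 3-methylbut-2-enoate
Product: 26 (1S,2S,3E,5R,7E,11R)-8-formyl-5-[(2E)-4-hydroxy-4-methylpent-2-en-1-yl]-1,5-dimethyl-12-oxabicyclo[9.1.0]dodeca-3,7-dien-2-yl 3-methylbut-2-enoate (CNP0164725.2), via macrocyclic aldol 25 (not isolated)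
Conditions: Bn2NH·CF3CO2H (1 equiv), PhMe, 1 mM by slow addition, 50 °C
Reagents that add atoms: none
Why: Proposed new method: the ammonium salt turns the unhindered C20 aldehyde into its enamine (the C6 aldehyde has a neopentyl α-carbon and enolises far more slowly), the enamine adds intramolecularly to the C6 aldehyde helped by the gem-disubstituted C4 and the rigid E-alkene and oxirane, and irreversible E1cB loss of water from aldol 25 followed by dienamine equilibration gives the thermodynamic E-enal (C5 trans to CHO) without putting any stereocentre at risk; the closest known reaction type is the amine-salt-catalysed intramolecular aldol condensation of dialdehydes to five- and six-membered cycloalkene carbaldehydes, extended here to an 11-membered ring.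

**Compound list**
1 | pent-1-en-4-yne | C#CCC=C | starting material
2 | (R)-2,2-dimethyl-1,3-dioxolane-4-carbaldehyde (D-glyceraldehyde acetonide) | O=C[C@H]1COC(C)(C)O1 | starting material
3 | (E)-dimethyl(2-methylpenta-1,4-dien-1-yl)alane, not isolated | C[Al](C)/C=C(\C)CC=C | intermediate
4 | (1S,2E)-1-[(4R)-2,2-dimethyl-1,3-dioxolan-4-yl]-3-methylhexa-2,5-dien-1-ol | C=CC/C(C)=C/[C@H](O)[C@H]1COC(C)(C)O1 | intermediate
5 | triethyl orthoacetate | CC(OCC)(OCC)OCC | starting material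
6 | 1-ethoxyvinyl ether of 4 (mixed ketene acetal), not isolated | C=CC/C(C)=C/[C@H](OC(=C)OCC)[C@H]1COC(C)(C)O1 | intermediate
7 | ethyl (3R,4E)-5-[(4S)-2,2-dimethyl-1,3-dioxolan-4-yl]-3-methyl-3-(prop-2-en-1-yl)pent-4-enoate | CCOC(=O)C[C@@](C)(CC=C)/C=C/[C@H]1COC(C)(C)O1 | intermediate
8 | (3R,4E)-5-[(4S)-2,2-dimethyl-1,3-dioxolan-4-yl]-3-methyl-3-(prop-2-en-1-yl)pent-4-en-1-ol | OCC[C@@](C)(CC=C)/C=C/[C@H]1COC(C)(C)O1 | intermediate
9 | tert-butyl{[(3R,4E)-5-[(4S)-2,2-dimethyl-1,3-dioxolan-4-yl]-3-methyl-3-(prop-2-en-1-yl)pent-4-en-1-yl]oxy}diphenylsilane | CC(C)(C)[Si](c1ccccc1)(c1ccccc1)OCC[C@@](C)(CC=C)/C=C/[C@H]1COC(C)(C)O1 | intermediate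
10 | (2S,3E,5R)-5-{2-[(tert-butyldiphenylsilyl)oxy]ethyl}-5-methylocta-3,7-diene-1,2-diol, not isolated | OC[C@@H](O)/C=C/[C@](C)(CC=C)CCO[Si](c1ccccc1)(c1ccccc1)C(C)(C)C | intermediate
11 | (2E,4R)-4-{2-[(tert-butyldiphenylsilyl)oxy]ethyl}-4-methylhepta-2,6-dienal | O=C/C=C/[C@](C)(CC=C)CCO[Si](c1ccccc1)(c1ccccc1)C(C)(C)C | intermediate
12 | hex-5-yn-1-ol | OCCCCC#C | starting material
13 | tert-butyl(hex-5-yn-1-yloxy)dimethylsilane | C#CCCCCO[Si](C)(C)C(C)(C)C | intermediate
14 | methylzinc acetylide of 13, not isolated | C[Zn]C#CCCCCO[Si](C)(C)C(C)(C)C | intermediate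
15 | (7R,8E,10R)-1-[(tert-butyldimethylsilyl)oxy]-10-{2-[(tert-butyldiphenylsilyl)oxy]ethyl}-10-methyltrideca-8,12-dien-5-yn-7-ol | O[C@H](/C=C/[C@](C)(CC=C)CCO[Si](c1ccccc1)(c1ccccc1)C(C)(C)C)C#CCCCCO[Si](C)(C)C(C)(C)C | intermediate
16 | (5Z,7R,8E,10R)-1-[(tert-butyldimethylsilyl)oxy]-10-{2-[(tert-butyldiphenylsilyl)oxy]ethyl}-10-methyl-6-(tributylstannyl)trideca-5,8,12-trien-7-ol | O[C@H](/C=C/[C@](C)(CC=C)CCO[Si](c1ccccc1)(c1ccccc1)C(C)(C)C)/C([Sn](CCCC)(CCCC)CCCC)=C/CCCCO[Si](C)(C)C(C)(C)C | intermediate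
17 | (5E,7R,8E,10R)-1-[(tert-butyldimethylsilyl)oxy]-10-{2-[(tert-butyldiphenylsilyl)oxy]ethyl}-6,10-dimethyltrideca-5,8,12-trien-7-ol | O[C@H](/C=C/[C@](C)(CC=C)CCO[Si](c1ccccc1)(c1ccccc1)C(C)(C)C)/C(C)=C/CCCCO[Si](C)(C)C(C)(C)C | intermediate
18 | (1R,2E,4R)-1-[(2R,3R)-3-{4-[(tert-butyldimethylsilyl)oxy]butyl}-2-methyloxiran-2-yl]-4-{2-[(tert-butyldiphenylsilyl)oxy]ethyl}-4-methylhepta-2,6-dien-1-ol (erythro epoxy alcohol) | O[C@H](/C=C/[C@](C)(CC=C)CCO[Si](c1ccccc1)(c1ccccc1)C(C)(C)C)[C@@]1(C)O[C@@H]1CCCCO[Si](C)(C)C(C)(C)C | intermediate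
19 | 3-methylbut-2-enoic acid (senecioic acid) | CC(C)=CC(=O)O | starting material
20 | (1S,2E,4R)-1-[(2S,3R)-3-{4-[(tert-butyldimethylsilyl)oxy]butyl}-2-methyloxiran-2-yl]-4-{2-[(tert-butyldiphenylsilyl)oxy]ethyl}-4-methylhepta-2,6-dien-1-yl 3-methylbut-2-enoate (threo epoxy ester) | CC(C)=CC(=O)O[C@@H](/C=C/[C@](C)(CC=C)CCO[Si](c1ccccc1)(c1ccccc1)C(C)(C)C)[C@@]1(C)O[C@@H]1CCCCO[Si](C)(C)C(C)(C)C | intermediate
21 | 2-methylbut-3-en-2-ol | C=CC(C)(C)O | starting material
22 | (1S,2E,4R,6E)-1-[(2S,3R)-3-{4-[(tert-butyldimethylsilyl)oxy]butyl}-2-methyloxiran-2-yl]-4-{2-[(tert-butyldiphenylsilyl)oxy]ethyl}-8-hydroxy-4,8-dimethylnona-2,6-dien-1-yl 3-methylbut-2-enoate | CC(C)=CC(=O)O[C@@H](/C=C/[C@](C)(C/C=C/C(C)(C)O)CCO[Si](c1ccccc1)(c1ccccc1)C(C)(C)C)[C@@]1(C)O[C@@H]1CCCCO[Si](C)(C)C(C)(C)C | intermediate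
23 | (1S,2E,4R,6E)-8-hydroxy-1-[(2S,3R)-3-(4-hydroxybutyl)-2-methyloxiran-2-yl]-4-(2-hydroxyethyl)-4,8-dimethylnona-2,6-dien-1-yl 3-methylbut-2-enoate | CC(C)=CC(=O)O[C@@H](/C=C/[C@](C)(C/C=C/C(C)(C)O)CCO)[C@@]1(C)O[C@@H]1CCCCO | intermediate
24 | (1S,2E,4R,6E)-8-hydroxy-4,8-dimethyl-1-[(2S,3R)-2-methyl-3-(4-oxobutyl)oxiran-2-yl]-4-(2-oxoethyl)nona-2,6-dien-1-yl 3-methylbut-2-enoate (seco-dialdehyde) | CC(C)=CC(=O)O[C@@H](/C=C/[C@](C)(C/C=C/C(C)(C)O)CC=O)[C@@]1(C)O[C@@H]1CCCC=O | intermediate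
25 | 11-membered β-hydroxy aldehyde (7-hydroxy-8-formyl-7,8-dihydro form of 26, epimers at the two new carbons), not isolated | CC(C)=CC(=O)O[C@H]1/C=C/[C@](C)(C/C=C/C(C)(C)O)CC(O)C(C=O)CC[C@H]2O[C@]12C | intermediate
26 | (1S,2S,3E,5R,7E,11R)-8-formyl-5-[(2E)-4-hydroxy-4-methylpent-2-en-1-yl]-1,5-dimethyl-12-oxabicyclo[9.1.0]dodeca-3,7-dien-2-yl 3-methylbut-2-enoate (CNP0164725.2) | CC(C)=CC(=O)O[C@H]1/C=C/[C@](C)(C/C=C/C(C)(C)O)C/C=C(/C=O)CC[C@H]2O[C@]12C | target

**Totals and risk**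

Total step count: 15. Longest linear sequence: 14 steps (steps 1–5, then 7–15, from pent-1-en-4-yne); step 6 is the one-step side branch.

Most likely to fail, in order:

Step 15 (macrocyclic aldol condensation; reversible aldol addition, oligomerisation or poor control of which aldehyde enolises). The fallback sets out from 24 and comes back at 26. The C20 aldehyde of 24, the only one that forms an enamine readily, is brominated at C7 with 4,4-dibromo-2,6-di-tert-butylcyclohexa-2,5-dienone and a catalytic secondary amine to give the α-bromo dialdehyde F1. PPh3 in MeCN converts it into the (1-formylalkyl)phosphonium bromide F2. Et3N then liberates the formyl-stabilised ylide F3, which at high dilution in warm PhMe closes the ring by an irreversible, E-selective intramolecular Wittig reaction on the C6 aldehyde to give 26 directly.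

Step 11 (Mitsunobu inversion at a carbinol flanked by a fully substituted oxirane carbon; slow SN2 or loss of stereochemical fidelity). The fallback sets out from 11 and comes back at 20. Alkynylation of 11 with 13 under (R,R)-ProPhenol and Me2Zn gives the C1-epimeric (7S)-propargylic alcohol F4. The same trans-hydrostannation gives the stannane F5, and the same methylation gives the (7S)-allylic alcohol F6, which already has the target configuration at C1. Acylation with 19, DCC and DMAP gives the senecioate F7. A reagent-controlled Shi epoxidation (D-fructose-derived ketone, KHSO5, K2CO3, MeCN/dimethoxymethane/H2O, 0 °C) then oxidises the only electron-rich trisubstituted alkene from the face that gives 20, with no inversion needed.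

Step 1 (modest anti/syn selectivity in the addition to glyceraldehyde acetonide, which would erode the enantiopurity of C4 if the epimers are not separable). The fallback sets out from 4, taken as the crude mixture with its syn epimer F8, and comes back at 4. The mixture is oxidised with Dess–Martin periodinane to the single enone F9, and chelation-controlled reduction with Zn(BH4)2 in Et2O at −30 °C (hydride delivered anti to the dioxolane CH2 in the zinc chelate) returns the anti alcohol 4.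

**Further compounds**
F1 | step 15 | C7-bromo derivative of 24 (α-bromo dialdehyde, bromine next to the C20 formyl group, C7 epimers) | CC(C)=CC(=O)O[C@@H](/C=C/[C@](C)(C/C=C/C(C)(C)O)CC=O)[C@@]1(C)O[C@@H]1CCC(Br)C=O
F2 | step 15 | C7-triphenylphosphonium bromide of 24 ((1-formylalkyl)phosphonium salt) | CC(C)=CC(=O)O[C@@H](/C=C/[C@](C)(C/C=C/C(C)(C)O)CC=O)[C@@]1(C)O[C@@H]1CCC(C=O)[P+](c1ccccc1)(c1ccccc1)c1ccccc1.[Br-]
F3 | step 15 | C7-triphenylphosphoranylidene derivative of 24 (formyl-stabilised ylide) | CC(C)=CC(=O)O[C@@H](/C=C/[C@](C)(C/C=C/C(C)(C)O)CC=O)[C@@]1(C)O[C@@H]1CCC(C=O)=P(c1ccccc1)(c1ccccc1)c1ccccc1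
F4 | step 11 | (7S,8E,10R)-1-[(tert-butyldimethylsilyl)oxy]-10-{2-[(tert-butyldiphenylsilyl)oxy]ethyl}-10-methyltrideca-8,12-dien-5-yn-7-ol | O[C@@H](/C=C/[C@](C)(CC=C)CCO[Si](c1ccccc1)(c1ccccc1)C(C)(C)C)C#CCCCCO[Si](C)(C)C(C)(C)C
F5 | step 11 | (5Z,7S,8E,10R)-1-[(tert-butyldimethylsilyl)oxy]-10-{2-[(tert-butyldiphenylsilyl)oxy]ethyl}-10-methyl-6-(tributylstannyl)trideca-5,8,12-trien-7-ol | O[C@@H](/C=C/[C@](C)(CC=C)CCO[Si](c1ccccc1)(c1ccccc1)C(C)(C)C)/C([Sn](CCCC)(CCCC)CCCC)=C/CCCCO[Si](C)(C)C(C)(C)C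
F6 | step 11 | (5E,7S,8E,10R)-1-[(tert-butyldimethylsilyl)oxy]-10-{2-[(tert-butyldiphenylsilyl)oxy]ethyl}-6,10-dimethyltrideca-5,8,12-trien-7-ol | O[C@@H](/C=C/[C@](C)(CC=C)CCO[Si](c1ccccc1)(c1ccccc1)C(C)(C)C)/C(C)=C/CCCCO[Si](C)(C)C(C)(C)C
F7 | step 11 | (5E,7S,8E,10R)-1-[(tert-butyldimethylsilyl)oxy]-10-{2-[(tert-butyldiphenylsilyl)oxy]ethyl}-6,10-dimethyltrideca-5,8,12-trien-7-yl 3-methylbut-2-enoate | CC(C)=CC(=O)O[C@@H](/C=C/[C@](C)(CC=C)CCO[Si](c1ccccc1)(c1ccccc1)C(C)(C)C)/C(C)=C/CCCCO[Si](C)(C)C(C)(C)C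
F8 | step 1 | (1R,2E)-1-[(4R)-2,2-dimethyl-1,3-dioxolan-4-yl]-3-methylhexa-2,5-dien-1-ol (syn epimer of 4) | C=CC/C(C)=C/[C@@H](O)[C@H]1COC(C)(C)O1
F9 | step 1 | (2E)-1-[(4R)-2,2-dimethyl-1,3-dioxolan-4-yl]-3-methylhexa-2,5-dien-1-one | C=CC/C(C)=C/C(=O)[C@H]1COC(C)(C)O1
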